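**Retrosynthetic overview** (prostanoid numbering, C1 = ester carbon, C20 = chain end)
- The target is the conjugated isomer of a 12-hydroxy-10-bromo-cyclopentenone carrying a 4,6-dienyl chain at C8; a C8-H to C4 proton shift gives the 5E,7E-dienone.
- That cyclopentenone comes from a conrotatory 4π electrocyclisation of a C8–C12 2-oxidopentadienyl (hydroxypentadienyl) cation, the ring closure the coral is presumed to use (allene oxide from 8-HPETE to preclavulone A). The cation is made from a 3-bromo-5-octenyl-2-furyl dienyl carbinol and water under a chiral Brønsted acid, so C10–Br, C12–OH and the C12 stereocentre arrive in the ring-forming event.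
- The carbinol comes from a 3-bromo-2-furyllithium (halogen dance of 2-bromo-5-octenylfuran) and an E,E-dienal ester (ene–diene cross-metathesis).
- There is only one ring; it is formed in the last step.

Assumption: compounds 1, 3, 6 and 7 are bought; the (R)-catalyst of step 5 is taken to give the C12 configuration of the target, and its mirror image is used if the sense of induction proves opposite.

**Step 1**
Reactants: 1 (2Z)-oct-2-en-1-ol
Product: 2 (2Z)-1-bromooct-2-ene
Conditions: PBr3 (0.4 equiv), Et2O, −10 → 0 °C
Reagents that add atoms: phosphorus tribromide, BrP(Br)Br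
Why: PBr3 bromination of a primary allylic alcohol (SN2 on the phosphite ester) at low temperature keeps the Z-alkene and avoids allylic transposition.

**Step 2**
Reactants: 3 2-bromofuran; 2 (2Z)-1-bromooct-2-ene
Product: 5 2-bromo-5-[(2Z)-oct-2-en-1-yl]furan, via 5-bromo-2-furyllithium 4 (not isolated)
Conditions: LiN(iPr)2 (1.05 equiv, commercial solution), THF, −78 °C; then 2, −78 → −40 °C
Reagents that add atoms: none
Why: The amide base removes the α-proton at C5 without halogen–lithium exchange (kinetic deprotonation), and the furyllithium is alkylated at the primary carbon of the allylic bromide (SN2), which keeps the Z-alkene.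

**Step 3**
Reactants: 6 methyl pent-4-enoate; 7 (2E,4E)-hexa-2,4-dienal
Product: 8 methyl (4E,6E)-8-oxoocta-4,6-dienoate
Conditions: second-generation Hoveyda–Grubbs catalyst [RuCl2(H2IMes)(=CH-C6H4-2-OiPr)] (5 mol %), 7 (3 equiv), CH2Cl2, 40 °C, propene vented
Reagents that add atoms: none
Why: Ene–diene olefin cross-metathesis: the Ru alkylidene from the terminal alkene engages only the electron-richer γ,δ-alkene of the dienal (the α,β-alkene is deactivated by the formyl group), releases propene and gives the E,E-dienal.

**Step 4**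
Reactants: 5 2-bromo-5-[(2Z)-oct-2-en-1-yl]furan; 8 methyl (4E,6E)-8-oxoocta-4,6-dienoate
Product: 11 methyl (4E,6E)-8-{3-bromo-5-[(2Z)-oct-2-en-1-yl]furan-2-yl}-8-hydroxyocta-4,6-dienoate, via 2-bromo-3-lithio-5-octenylfuran 9 (not isolated), via 3-bromo-2-lithio-5-octenylfuran 10 (not isolated)
Conditions: LiN(iPr)2 (1.1 equiv, commercial solution), THF, −78 °C, 1 h; then 8 (1.0 equiv), −78 °C; aq. NH4Cl
Reagents that add atoms: none
Why: Base-induced halogen dance: kinetic lithiation ortho to bromine is followed by bromine migration to the more stable 3-bromo-2-furyllithium, which adds 1,2 to the aldehyde faster than to the ester; the carbinol centre is racemic and is erased in step 5.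

**Step 5**
Reactants: 11 methyl (4E,6E)-8-{3-bromo-5-[(2Z)-oct-2-en-1-yl]furan-2-yl}-8-hydroxyocta-4,6-dienoate
Product: 14 methyl (5E,7E)-7-[(2R)-4-bromo-2-hydroxy-2-[(2Z)-oct-2-en-1-yl]-5-oxocyclopent-3-en-1-ylidene]hept-5-enoate, via hydroxypentadienyl cation 12 (not isolated), via trans-dienylcyclopentenone 13 (not isolated)
Conditions: (R)-3,3′-bis(2,4,6-triisopropylphenyl)-1,1′-binaphthyl-2,2′-diyl N-triflylphosphoramide (10 mol %), H2O (10 equiv), PhMe, 0 → 23 °C; then Et3N (3 equiv), 23 °C
Reagents that add atoms: water, O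
Why: Proposed new method: the chiral acid ionises the doubly allylic furyl carbinol, water adds at the octenyl-bearing furan carbon (captures at C4 or C6 are reversible), and ring opening gives the O-protonated enol 12, whose conrotatory 4π closure C8–C12 inside the chiral phosphoramidate ion pair sets C12 (C8 is set trans to OH and then erased); Et3N then moves the C8 proton to C4 through the trienol(ate) to the thermodynamic 5E,7E-dienone (minor 7Z isomer removed by chromatography); closest known reaction types are the chiral-Brønsted-acid-catalysed aza-Piancatelli rearrangement and the Dy(OTf)3-catalysed oxa-Piancatelli rearrangement of 5-substituted furylcarbinols, which forms the quaternary C–O centre.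

**Compound list**
1 | (2Z)-oct-2-en-1-ol | CCCCC/C=C\CO | starting material
2 | (2Z)-1-bromooct-2-ene | CCCCC/C=C\CBr | intermediate
3 | 2-bromofuran | Brc1ccco1 | starting material
4 | 5-bromo-2-furyllithium | [Li]c1ccc(Br)o1 | intermediate
5 | 2-bromo-5-[(2Z)-oct-2-en-1-yl]furan | CCCCC/C=C\Cc1ccc(Br)o1 | intermediate
6 | methyl pent-4-enoate | COC(=O)CCC=C | starting material
7 | (2E,4E)-hexa-2,4-dienal | C/C=C/C=C/C=O | starting material
8 | methyl (4E,6E)-8-oxoocta-4,6-dienoate | COC(=O)CC/C=C/C=C/C=O | intermediate
9 | 2-bromo-3-lithio-5-[(2Z)-oct-2-en-1-yl]furan | CCCCC/C=C\Cc1cc([Li])c(Br)o1 | intermediate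
10 | 3-bromo-2-lithio-5-[(2Z)-oct-2-en-1-yl]furan | CCCCC/C=C\Cc1cc(Br)c([Li])o1 | intermediate
11 | methyl (4E,6E)-8-{3-bromo-5-[(2Z)-oct-2-en-1-yl]furan-2-yl}-8-hydroxyocta-4,6-dienoate (racemic at the carbinol carbon) | CCCCC/C=C\Cc1cc(Br)c(C(O)/C=C/C=C/CCC(=O)OC)o1 | intermediate
12 | C8–C12 hydroxypentadienyl cation (O-protonated ring-opened enol: C9–OH enol, C10–Br, protonated C12 carbonyl, C9 and C12 cis on C10=C11) | CCCCC/C=C\CC(=[OH+])/C=C(Br)\C(O)=C\C=C\C=C\CCC(=O)OC | intermediate
13 | methyl (4E,6E)-7-[(1S,5S)-3-bromo-5-hydroxy-5-[(2Z)-oct-2-en-1-yl]-2-oxocyclopent-3-en-1-yl]hepta-4,6-dienoate | CCCCC/C=C\C[C@@]1(O)C=C(Br)C(=O)[C@H]1/C=C/C=C/CCC(=O)OC | intermediate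
14 | methyl (5E,7E)-7-[(2R)-4-bromo-2-hydroxy-2-[(2Z)-oct-2-en-1-yl]-5-oxocyclopent-3-en-1-ylidene]hept-5-enoate | CCCCC/C=C\C[C@@]1(O)C=C(Br)C(=O)/C1=C/C=C/CCCC(=O)OC | target

**Step count**
Total: 5 steps. Longest linear sequence: 4 steps (1 → 2 → 5 → 11 → 14; steps 1, 2, 4, 5).

**Three steps most likely to fail**

Step 5. The enantioselective oxa-variant with water is unproven. The dienyl cation may also be captured at C4 (then lactonise onto the ester) or close on itself as a pentadienyl cation. Fallback: set out from 11 and give up asymmetric induction in the ring closure. Dy(OTf)3 (10 mol %) in MeCN–H2O at 60 °C gives 13 together with its mirror image ent-13 F1. Et3N then gives 14 together with ent-14 F2. The two are separated by preparative supercritical-fluid chromatography on an amylose tris(3,5-dimethylphenylcarbamate) phase, and the route is rejoined at 14.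

Step 4. The halogen dance may be incomplete, or the base may attack the furfurylic/allylic CH2. Fallback: set out from 2 and bought 2,3-dibromofuran. LiN(iPr)2 removes the only α-proton to give 4,5-dibromo-2-furyllithium F3. Alkylation with 2 gives 2,3-dibromo-5-[(2Z)-oct-2-en-1-yl]furan F4. n-BuLi (1.0 equiv, THF, −78 °C) then exchanges the α-bromine selectively, so that 10 is reached by halogen–lithium exchange without any bromine migration. The route is rejoined at 10, which takes up 8 as in step 4.

Step 3. The Ru carbene may also cut the α,β-alkene of the dienal or give E/Z mixtures. Fallback: set out from 6. Cross-metathesis with crotonaldehyde (same Ru catalyst) gives methyl (4E)-6-oxohex-4-enoate F5. A Wittig reaction with (triphenylphosphoranylidene)acetaldehyde (PhMe, 80 °C) extends it by two carbons, and the route is rejoined at 8.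

**Further compounds**
F1 | step 5 | methyl (4E,6E)-7-[(1R,5R)-3-bromo-5-hydroxy-5-[(2Z)-oct-2-en-1-yl]-2-oxocyclopent-3-en-1-yl]hepta-4,6-dienoate (ent-13) | CCCCC/C=C\C[C@]1(O)C=C(Br)C(=O)[C@@H]1/C=C/C=C/CCC(=O)OC
F2 | step 5 | methyl (5E,7E)-7-[(2S)-4-bromo-2-hydroxy-2-[(2Z)-oct-2-en-1-yl]-5-oxocyclopent-3-en-1-ylidene]hept-5-enoate (ent-14) | CCCCC/C=C\C[C@]1(O)C=C(Br)C(=O)/C1=C/C=C/CCCC(=O)OC
F3 | step 4 | 4,5-dibromo-2-furyllithium | [Li]c1cc(Br)c(Br)o1
F4 | step 4 | 2,3-dibromo-5-[(2Z)-oct-2-en-1-yl]furan | CCCCC/C=C\Cc1cc(Br)c(Br)o1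
F5 | step 3 | methyl (4E)-6-oxohex-4-enoate | COC(=O)CC/C=C/C=O
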